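## Retrosynthetic overview

- Target 11 is a chroman-4-one (ring A: dimethoxybenzo ring; ring C: pyranone ring) whose C3 is the spiro atom of a benzocyclobutene (ring B: dimethoxybenzene; ring D: cyclobutene).
- Key disconnection: both aryl–C(sp3) bonds of ring D (ring-B carbon–C3 and ring-B carbon–CH2) are cut at once. This is a formal [2+2] annulation of racemic 5,7-dimethoxy-3-methylchroman-4-one 6 with 1-bromo-2-iodo-3,4-dimethoxybenzene 9 under palladium catalysis: asymmetric α-arylation, then methyl C(sp3)–H arylation in the same flask.
- Enabling feature: C3 of ring C is the only α-carbon of the C4 ketone and carries the future ring-D CH2 as a methyl group. As an enolate it is the nucleophile for the first aryl bond. Once arylated it is quaternary (no α-H, no β-H towards palladium), and its methyl C–H bonds sit in a 1,4-relation to the bromine-bearing carbon of ring B, so a five-membered palladacycle can close ring D.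
- Order of ring formation: ring A is bought (3,5-dimethoxyphenol) and ring C is closed on it; ring B is bought (4-bromoveratrole) and iodinated; ring D is formed last, together with the only stereocenter (ligand control).

Key step: step 4

Assumption: the sense of induction of the chiral phosphine in step 4 cannot be predicted with certainty for this enolate; the ligand is used as whichever antipode a first test shows to deliver the (S)-configured quaternary carbon.

## Route

Step 1
Reactants: 1 3,5-dimethoxyphenol; 2 3-chloropropanoic acid
Product: 4 5,7-dimethoxychroman-4-one, via chloroethyl ketone 3 (not isolated)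
Conditions: TfOH (neat), 80 °C; then 2 M NaOH (aq), 0 °C to rt
Reagents that add atoms: none
Why: Friedel–Crafts acylation of the electron-rich phenol ortho to OH (favoured by hydrogen-bond stabilisation of the ortho-acyl phenol) should give 3, and base then closes ring C by intramolecular Williamson etherification (6-exo-tet, or E1cB/oxa-Michael); no stereocenter is formed.

Step 2
Reactants: 4 5,7-dimethoxychroman-4-one
Product: 6 rac-5,7-dimethoxy-3-methylchroman-4-one, via lithium enolate 5 (not isolated)
Conditions: LiN(SiMe3)2 (1.05 equiv), THF, −78 °C; MeI, −78 to 0 °C
Reagents that add atoms: iodomethane, CI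
Why: Kinetic enolate formation at C3, the only enolisable position of the aryl ketone, followed by SN2 methylation (enolate alkylation) should give 6; the C3 stereocenter forms as a racemate, which does not matter because C3 is planarised again as an enolate in step 4.

Step 3
Reactants: 7 4-bromo-1,2-dimethoxybenzene
Product: 9 1-bromo-2-iodo-3,4-dimethoxybenzene, via aryllithium 8 (not isolated)
Conditions: LiN(iPr)2 (1.1 equiv), THF, −78 °C; I2, −78 °C to rt
Reagents that add atoms: iodine, II
Why: Directed ortho-metalation should remove the hydrogen between bromine and the methoxy group (most acidic through the inductive effect of Br and coordination by OMe), and iodine quench of the aryllithium puts iodine on the methoxy-flanked carbon; no stereocenter is formed.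

Step 4
Reactants: 6 rac-5,7-dimethoxy-3-methylchroman-4-one; 9 1-bromo-2-iodo-3,4-dimethoxybenzene (1.1 equiv)
Product: 11 (7S)-4,5,5',7'-tetramethoxyspiro[bicyclo[4.2.0]octa-1,3,5-triene-7,3'-chroman]-4'-one, via bromoaryl ketone 10 (not isolated)
Conditions: Pd2(dba)3 (2.5 mol %), 2-(dicyclohexylphosphino)-2'-(dimethylamino)-1,1'-binaphthyl (6 mol %, its enantiomer chosen for (S)-10), NaOtBu (1.3 equiv), toluene, 60 °C; then, same flask, toluene exchanged for DMF, Pd(OAc)2 (5 mol %), P(tBu)3·HBF4 (10 mol %), K2CO3 (2 equiv), 140 °C
Reagents that add atoms: none
Why: Proposed new method: zerovalent palladium bearing the bulky chiral monophosphine inserts into the weaker C–I bond of 9, the sodium enolate of 6 replaces iodide on divalent palladium, and C–C reductive elimination from the C-bound aryl palladium enolate gives 10; after the switch to P(tBu)3 and carbonate at 140 °C, oxidative addition into the remaining C–Br bond, carbonate-assisted concerted metalation–deprotonation of the C3 methyl group and C(sp2)–C(sp3) reductive elimination give 11. The closest known reaction types are the enantioselective palladium-catalysed α-arylation of α-methyl benzo-fused cyclic ketones (2-methyl-1-tetralone class) and the Pd(OAc)2/P(tBu)3-catalysed C(sp3)–H arylation of 2-bromoaryl compounds with a benzylic quaternary carbon bearing a methyl group, which gives benzocyclobutenes; new are their merger through a 1,2-dihaloarene into a formal [2+2] annulation and the use of a di-ortho-substituted aryl iodide in the asymmetric event. Ring D is the only ring closed, and it closes by reductive elimination from the five-membered palladacycle (Pd, ring-B carbon, ring-B carbon, C3, CH2), a formal 4-exo closure. The C3 stereocenter is set in the first event by ligand-controlled selection between the enantiotopic faces of the enolate; once formed it is quaternary, cannot epimerise and is not touched by the C–H arylation, so the (S) configuration of 10 is carried into 11. The step needs halogen site selectivity (C–I before C–Br at 60 °C, which places C3 on the methoxy-flanked ring-B carbon), C–H site selectivity (primary methyl C–H over the secondary OCH2 C–H of ring C, the usual preference of concerted metalation–deprotonation) and a palladium intermediate without escape routes, which the substrate secures because arylated C3 has no α-hydrogen (no enolate O-arylation to a benzofuran) and no β-hydrogen available to palladium.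

## Compound list

1 | 3,5-dimethoxyphenol | COc1cc(O)cc(OC)c1 | starting material
2 | 3-chloropropanoic acid | OC(=O)CCCl | starting material
3 | 3-chloro-1-(2-hydroxy-4,6-dimethoxyphenyl)propan-1-one | COc1cc(O)c(C(=O)CCCl)c(OC)c1 | intermediate
4 | 5,7-dimethoxychroman-4-one | COc1cc(OC)c2c(c1)OCCC2=O | intermediate
5 | lithium 5,7-dimethoxy-2H-chromen-4-olate | COc1cc(OC)c2c(c1)OCC=C2O[Li] | intermediate
6 | rac-5,7-dimethoxy-3-methylchroman-4-one | COc1cc(OC)c2c(c1)OCC(C)C2=O | intermediate
7 | 4-bromo-1,2-dimethoxybenzene | COc1ccc(Br)cc1OC | starting material
8 | (6-bromo-2,3-dimethoxyphenyl)lithium | [Li]c1c(Br)ccc(OC)c1OC | intermediate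
9 | 1-bromo-2-iodo-3,4-dimethoxybenzene | COc1ccc(Br)c(I)c1OC | intermediate
10 | (S)-3-(6-bromo-2,3-dimethoxyphenyl)-5,7-dimethoxy-3-methylchroman-4-one | COc1cc(OC)c2c(c1)OC[C@](C)(c1c(Br)ccc(OC)c1OC)C2=O | intermediate
11 | (7S)-4,5,5',7'-tetramethoxyspiro[bicyclo[4.2.0]octa-1,3,5-triene-7,3'-chroman]-4'-one (CNP0192565.1; spiro carbon = chromanone C3, bonded to the ring-B carbon that is flanked by a methoxy group) | COc1cc(OC)c2c(c1)OC[C@@]1(Cc3ccc(OC)c(OC)c31)C2=O | target

## Step count and risks

Total step count: 4 (steps 1, 2 and 4 in the main line, step 3 for the arene partner).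
Longest linear sequence: 3 steps (1 → 4 → 6 → 11).

Steps most likely to fail:

1. Step 4. What may go wrong: the di-ortho-substituted arylpalladium iodide may fail to capture the fully substituted enolate, so the first event does not turn over, or the ligand may discriminate poorly between the enolate faces. Fallback in known chemistry, setting out from 4 and from aryllithium 8 and returning at 10: 4 is C-acylated (NaH, dimethyl carbonate, THF, reflux) to methyl 5,7-dimethoxy-4-oxochroman-3-carboxylate F1. Aryllithium 8, generated as in step 3, is quenched with B(OiPr)3 and worked up with aqueous HCl to (6-bromo-2,3-dimethoxyphenyl)boronic acid F2. Boron–lead exchange (Pb(OAc)4, Hg(OAc)2 cat., CHCl3, 40 °C) converts F2 into (6-bromo-2,3-dimethoxyphenyl)lead triacetate F3. Pinhey arylation of F1 with F3 (pyridine, CHCl3, 60 °C), a reaction that tolerates di-ortho-substituted aryl groups, should give methyl 3-(6-bromo-2,3-dimethoxyphenyl)-5,7-dimethoxy-4-oxochroman-3-carboxylate F4. Krapcho dealkoxycarbonylation (LiCl, wet DMSO, 130 °C) should give racemic 3-(6-bromo-2,3-dimethoxyphenyl)-5,7-dimethoxychroman-4-one F5. Asymmetric phase-transfer methylation of F5 (MeI, N-(9-anthracenylmethyl)cinchonidinium bromide or its cinchoninium pseudoenantiomer, 50% aq KOH, toluene, −20 °C) then sets the quaternary centre and returns the route at 10. Compound 10 is isolated and closed to 11 by the second stage of step 4 run on its own (Pd(OAc)2, P(tBu)3·HBF4, K2CO3, DMF, 140 °C), which is the known benzocyclobutene-forming C(sp3)–H arylation.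

2. Step 3. What may go wrong: aryllithium 8 may equilibrate by halogen dance or lose LiBr to an aryne before the iodine quench. Fallback, setting out from 7 and returning at 9: 7 is deprotonated in the presence of the electrophile (LiN(iPr)2 added to 7 and Me3SiCl, THF, −78 °C, in situ quench), so that the aryllithium never accumulates, to give (6-bromo-2,3-dimethoxyphenyl)trimethylsilane F6. Ipso-iododesilylation (ICl, CH2Cl2, 0 °C) should then give 9.

3. Step 2. What may go wrong: proton transfer between enolate 5 and product 6 may lead to double methylation, and the enolate may open ring C by E1cB loss of the aryloxide. Fallback, setting out from 4 and returning at 6: condensation of 4 with N,N-dimethylformamide dimethyl acetal (neat, 100 °C) should give (E)-3-[(dimethylamino)methylene]-5,7-dimethoxychroman-4-one F7. Hydrogenation with hydrogenolysis of the amine (H2, Pd on carbon (Pd/C), EtOH, rt) should give 6; this sequence can introduce only one methyl group.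

## Further compounds

F1 | step 4 | methyl 5,7-dimethoxy-4-oxochroman-3-carboxylate (racemic) | COC(=O)C1COc2cc(OC)cc(OC)c2C1=O
F2 | step 4 | (6-bromo-2,3-dimethoxyphenyl)boronic acid | COc1ccc(Br)c(B(O)O)c1OC
F3 | step 4 | (6-bromo-2,3-dimethoxyphenyl)lead triacetate | CC(=O)O[Pb](OC(C)=O)(OC(C)=O)c1c(Br)ccc(OC)c1OC
F4 | step 4 | methyl 3-(6-bromo-2,3-dimethoxyphenyl)-5,7-dimethoxy-4-oxochroman-3-carboxylate (racemic) | COC(=O)C1(c2c(Br)ccc(OC)c2OC)COc2cc(OC)cc(OC)c2C1=O
F5 | step 4 | 3-(6-bromo-2,3-dimethoxyphenyl)-5,7-dimethoxychroman-4-one (racemic) | COc1cc(OC)c2c(c1)OCC(c1c(Br)ccc(OC)c1OC)C2=O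
F6 | step 3 | (6-bromo-2,3-dimethoxyphenyl)trimethylsilane | COc1ccc(Br)c([Si](C)(C)C)c1OC
F7 | step 2 | (E)-3-[(dimethylamino)methylene]-5,7-dimethoxychroman-4-one | COc1cc(OC)c2c(c1)OC/C(=C\N(C)C)C2=O
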